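## Analysis of the target

The target is a daucane (carotane) sesquiterpenoid ester built on a trans-fused bicyclo[5.3.0]decane. Ring A (cyclopentane, C1–C5) carries the angular methyl C15 on quaternary C1 and a tertiary carbinol at C4 that bears the isopropyl group. Ring B (cycloheptane, C1 and C5–C10) carries the 3-methylbutanoate at C6, a spiro-epoxide at C8 (C14 is the epoxide CH2) and a cis-diol at C9/C10.

There are seven stereocentres, contiguous from C4 round to C1 (1S,4R,5S,6S,8S,9S,10S). Taking the face of C15 as β, the C4 hydroxyl is β, while H-5, the C6 ester oxygen, the epoxide oxygen on C8 and both C9/C10 hydroxyls are α.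

The sensitive groups are the spiro-epoxide next to a free diol (opened by acid, migrated by base), the base-labile ester, and the C4 hydroxyl, which is β to C6. Any intermediate with a carbonyl at C6 is therefore a tertiary aldol that can undergo retro-aldol cleavage or dehydration.

The hard points are the quaternary C1 at a trans ring fusion, its configuration relative to the remote C4, and four functionalised carbons on a medium ring.

Two features of this structure invite the route:
- **Ring B pattern.** The oxygenated carbons C6 and C8 are 1,3-related through the C7 methylene and are followed by C9–C10 leading into quaternary C1. This is the pattern of a 3-siloxycyclohept-3-enone with two new sp3 centres across the ring, which a Brook rearrangement-mediated [3+4] annulation delivers by forming C7–C8 and C1–C10 together.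
- **Ring A pattern.** The chain C15–C1–C2–C3–C4(OH)–isopropyl is the methyl-to-isopropyl axis of the p-menthane terpinen-4-ol, with the carbinol stereocentre already in place.

## Retrosynthetic reasoning

**24 to 23.** The two C–O bonds of the spiro-epoxide (C8–O, C14–O) are cut last, giving the exocyclic alkene 23. The epoxide is the most fragile group, and the free C9 hydroxyl of 23 can deliver the oxygen to the α face under near-neutral conditions. The forward step must be a hydroxyl-directed epoxidation that spares the ester.

**23 to 20 (through 22 and 21).** The C8=C14 bond is cut back to the C8 ketone, with the diol masked as the acetonide 21. Bringing C14 in as a single methylene onto a ketone avoids carrying an extra carbon through the ring construction. The forward olefination must be non-basic, because 21 is a β-acyloxy ketone.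

**20 to 19.** Both C–O bonds at C9 and C10 are cut together to the cis-enone 19. A syn-dihydroxylation sets both centres at once, and the angular C15 methyl on the neighbouring C1 shields the β face.

**19 to 15 (through 17 and 16).** The enone is recognised as the unmasked form of the 2-siloxy allylsilane in 17. The ester C–O bond is cut to alcohol 16 and the C6–H bond to ketone 15. Working in this order keeps C8 masked as a silyl enol ether while C6 is reduced and acylated, so the C6/C8 1,3-dicarbonyl is never free. The forward reduction must deliver hydride from the β face, which the C4 hydroxyl can direct.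

**15 to 7 plus 11 (key disconnection).** Ring B is cut at C7–C8 and C1–C10. These two bonds separate a ten-carbon ring-A piece, methyl ketone 7 (C1–C7, C15, isopropyl), from a three-carbon piece, acylsilane 11 (C8–C10). Cutting here makes the C6 and C8 oxygens the two carbonyl groups of the partners. The gain is ring B, the quaternary C1 and the ring fusion in one operation from a monocyclic cyclopentene. The forward reaction has to form C1–C10 on the isopropyl face of ring A and leave C6 and C8 differentiated.

**7 to 1 (through 6, 4, 3 and 2).** The C5=C1 bond of 7 is cut by a retro-aldol condensation to the 1,6-keto aldehyde 3 (C7 is added later as a methyl nucleophile to aldehyde 4). Reconnecting the two carbonyl carbons of 3 gives the cyclohexene 2, the silyl ether of (S)-terpinen-4-ol 1. In the forward sense the six-membered ring of the terpene is contracted to ring A, and its carbinol carbon becomes C4 with the correct configuration. The silyl ether is needed only while an aldehyde is β to the C4 oxygen.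

**11 to 8 (through 10).** The acylsilane is cut to methoxyallene 8 through the bis-silylated allene 10, the standard masked form of an acryloylsilane.

## Alternatives that were turned down

**Alternative 1: ring-closing metathesis at C9=C10 (the textbook route).**
- Disconnection: C9=C10 of cycloheptenone A3 (the silyl ether analogue of 19), with C1–C10 and C5–C6 made earlier one bond at a time.
- Forward key step: copper-catalysed asymmetric conjugate addition of a vinyl nucleophile to 3-methylcyclopent-2-en-1-one A1, aldol trapping at C5, isopropyl addition to the C4 ketone, elaboration to diene A2, then closure with the second-generation Grubbs catalyst to A3.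
- Why turned down:
  - Vinyl addition to a β-substituted cyclopentenone to make a quaternary centre is one of the least reliable asymmetric conjugate additions.
  - The isopropyl nucleophile must add to an enolisable β-alkoxy ketone, which invites enolisation and β-elimination.
  - The metathesis joins a neopentyl vinyl group on a quaternary carbon to an electron-poor vinyl ketone, both poor partners.
  - Ring B is assembled bond by bond and none of its oxygens arrives with the ring-forming step, so the route is long and linear.

**Alternative 2: insertion of a single carbon (C9) into a six-membered ring.**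
- Disconnection: C8–C9 and C9–C10 of A3, leading back to the trans-hydrindanone A4.
- Forward key step: silyl enol ether formation from A4 towards C10, cyclopropanation and FeCl3-mediated ring opening/elimination to A3.
- Why turned down:
  - The edit is reliable but moves the whole problem into A4, which already contains quaternary C1, the C4 carbinol, the trans fusion and the C6 oxygen.
  - No cheap enantiopure hydrindane carries oxygen at the carbons that become C4 and C6, so A4 needs a synthesis as long as the target's.
  - Kinetic enolisation of A4 goes towards C7, away from the neopentyl C10, where the β-silyloxy group at C6 would eliminate. The new carbon would be inserted on the wrong side of C8.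

**Alternative 3: carbonyl-ene closure of C6–C7.**
- Disconnection: C6–C7, leading back to the ring-A aldehyde A5, whose C1 side chain carries the protected C9/C10 diol and an isopropenyl group.
- Forward key step: Me2AlCl-promoted intramolecular ene reaction of the C6 aldehyde with the isopropenyl group, giving the 3-methylenecycloheptanol A6 with the C6 hydroxyl and C8=C14 in one step.
- Why turned down:
  - The ring closure is attractive, but A5 needs quaternary C1 bearing an erythro-dioxygenated chain set by acyclic stereocontrol, plus a trans, epimerisable C5 aldehyde next to the C4 carbinol (prone to retro-aldol).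
  - The C6 configuration would rest on an uncertain seven-membered ene transition state.
  - Reaching A5 would cost more steps than the ring closure saves.

Key step: step 8

Assumptions and conventions: enantiopure (S)-(+)-terpinen-4-ol is taken as commercially available. Daucane numbering is used throughout (C1 quaternary, C15 its methyl, C4 the carbinol carbon, C5 the ring-fusion CH, C6 the ester carbon, C8 the spiro carbon, C14 its one-carbon substituent). β is the face of C15, α the opposite face.

## Route

Step 1
Reactants: 1 (S)-terpinen-4-ol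
Product: 2 triethyl{[(1S)-4-methyl-1-(propan-2-yl)cyclohex-3-en-1-yl]oxy}silane
Conditions: Et3SiOSO2CF3, 2,6-lutidine, CH2Cl2, 0 °C
Reagents that add atoms: triethylsilyl trifluoromethanesulfonate, CC[Si](CC)(CC)OS(=O)(=O)C(F)(F)F
Why: Silyl triflate silylation of the hindered tertiary alcohol; the ether blocks retro-aldol cleavage and makes the C4 oxygen a poor leaving group while an aldehyde sits β to it in steps 2–4. No stereocentre is touched.

Step 2
Reactants: 2 triethylsilyl ether of terpinen-4-ol
Product: 3 (3S)-6-oxo-3-(propan-2-yl)-3-[(triethylsilyl)oxy]heptanal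
Conditions: O3, CH2Cl2/MeOH, −78 °C; then Me2S
Reagents that add atoms: ozone, [O-][O+]=O
Why: Ozonolysis of the trisubstituted ring alkene with reductive work-up opens the p-menthene to the 1,6-keto aldehyde; the quaternary silyloxy carbon (future C4) is not involved.

Step 3
Reactants: 3 keto aldehyde
Product: 4 (5R)-2-methyl-5-(propan-2-yl)-5-[(triethylsilyl)oxy]cyclopent-1-ene-1-carbaldehyde
Conditions: piperidine (cat.), AcOH (cat.), toluene, 60 °C
Reagents that add atoms: none
Why: Amine-catalysed intramolecular aldol condensation (5-enolexo): the aldehyde enamine attacks the methyl ketone, and the new free tertiary hydroxyl, more easily protonated than the silyl ether oxygen, is lost to give the conjugated enal. This contracts the six-membered ring of 1 to ring A with C4 unchanged.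

Step 4
Reactants: 4 silyloxy enal
Product: 6 (1R)-2-(1-hydroxyethyl)-3-methyl-1-(propan-2-yl)cyclopent-2-en-1-ol (both carbinol epimers), via triethylsilyl ether of the secondary alcohol 5 (not isolated)
Conditions: MeMgBr, THF, −78 → 0 °C; then Bu4NF, rt
Reagents that add atoms: methylmagnesium bromide, C[Mg]Br
Why: Grignard 1,2-addition to the aldehyde brings in C7, then fluoride cleaves the tertiary silyl ether in the same flask. The new carbinol centre is not controlled because it is oxidised in step 5.

Step 5
Reactants: 6 diol
Product: 7 1-[(5R)-5-hydroxy-2-methyl-5-(propan-2-yl)cyclopent-1-en-1-yl]ethan-1-one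
Conditions: MnO2, CH2Cl2, rt
Reagents that add atoms: none
Why: MnO2 oxidises only the allylic secondary alcohol. The free C4 hydroxyl is now β to the carbonyl through an sp2 carbon, so retro-aldol cleavage (which would need a vinyl anion) and dehydration are both impossible.

Step 6
Reactants: 8 methoxyallene (1-methoxypropa-1,2-diene)
Product: 10 tert-butyl[1-methoxy-3-(trimethylsilyl)propa-1,2-dien-1-yl]dimethylsilane, via tert-butyl(1-methoxypropa-1,2-dien-1-yl)dimethylsilane 9 (not isolated)
Conditions: n-BuLi, THF, −78 °C, then t-BuMe2SiCl; n-BuLi, −78 °C, then Me3SiCl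
Reagents that add atoms: tert-butyldimethylsilyl chloride, CC(C)(C)[Si](C)(C)Cl; chlorotrimethylsilane, C[Si](C)(C)Cl
Why: α-Lithiation of the alkoxyallene and C-silylation, then γ-lithiation of the 1-silyl allene and a second silylation (sequential metalation of alkoxyallenes).

Step 7
Reactants: 10 bis-silylated methoxyallene
Product: 11 (2E)-1-[tert-butyl(dimethyl)silyl]-3-(trimethylsilyl)prop-2-en-1-one
Conditions: 1 M HCl, THF, 0 °C → rt
Reagents that add atoms: water, O
Why: Acid hydrolysis of the allenyl enol ether (protonation at the central carbon, loss of methanol) gives the acylsilane; the E isomer is the thermodynamic product.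

Step 8
Reactants: 7 methyl ketone; 11 β-silyl acryloylsilane
Product: 15 8-[(tert-butyldimethylsilyl)oxy]-4β-hydroxy-10α-(trimethylsilyl)-14-nor-5α-dauc-8-en-6-one, via dilithium 1,2-adduct 12 (not isolated), via dilithium cis-dialkenylcyclopropanolate 13 (not isolated), via dilithium enolate 14 (not isolated)
Conditions: LiN(iPr)2 (2.2 equiv), THF, −78 °C; add 11, −78 → −20 °C; AcOH, −78 °C
Reagents that add atoms: none
Why: Double deprotonation gives the lithium alkoxide/cross-conjugated enolate of 7, whose C7 adds 1,2 to the acylsilane carbonyl of 11 (the β-silyl group blocks conjugate addition) to give 12. Brook rearrangement (silicon from C8 to oxygen) unveils a siloxyallyl lithium that closes onto the C6 ketone (3-exo-trig) to the cis-1,2-dialkenylcyclopropanolate 13, which undergoes a strain- and alkoxide-accelerated oxy-Cope rearrangement through the boat transition state, forming C1–C10 and closing ring B by [3,3] ring expansion to 14. The closest known reaction type is the Brook rearrangement-mediated [3+4] annulation of β-silyl acryloylsilanes with lithium enolates of alkenyl methyl ketones, cyclic ones included. C1 is controlled by C4: the lithium that bridges the C6 oxygen and the C4 alkoxide in 13 and in the boat can do so only when the C4–O bond lies on the ring-A face turned away from the incoming C8–C10 unit, so C10 bonds to C1 on the isopropyl face and C15 ends β. C10 is controlled by the E geometry of 11, which puts the silyl group outside in the boat, trans to C15. C5 is set when enolate 14 is protonated at −78 °C from the α face, anti to the perpendicular C15 methyl and to the lithium alkoxide, giving the trans fusion; the thermodynamic preference (C6 anti to the isopropyl group, hydrogen bond to the C4 hydroxyl) points the same way. The step needs α′- rather than γ-deprotonation of 7 (kinetic base at −78 °C) and survival of the C4 oxygen, which as a lithium alkoxide can neither leave by β-elimination nor start a retro-aldol while C5 is part of an enolate.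

Step 9
Reactants: 15 bicyclic β-hydroxy ketone
Product: 16 8-[(tert-butyldimethylsilyl)oxy]-10α-(trimethylsilyl)-14-nor-5α-dauc-8-ene-4β,6α-diol
Conditions: Me4NBH(OAc)3, MeCN/AcOH, −35 °C
Reagents that add atoms: none
Why: Hydroxyl-directed (Saksena–Evans) reduction: the C4 hydroxyl exchanges onto boron and delivers hydride intramolecularly to the β face of C6, giving the anti-1,3-diol, that is the 6α-alcohol. The reagent does not reduce carbonyls that lack a β-hydroxyl, and the low temperature should spare the silyl enol ether that masks C8.

Step 10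
Reactants: 16 diol
Product: 17 8-[(tert-butyldimethylsilyl)oxy]-4β-hydroxy-10α-(trimethylsilyl)-14-nor-5α-dauc-8-en-6α-yl 3-methylbutanoate
Conditions: 3-methylbutanoic anhydride, DMAP, Et3N, CH2Cl2, rt
Reagents that add atoms: 3-methylbutanoic anhydride, CC(C)CC(=O)OC(=O)CC(C)C
Why: DMAP-catalysed acylation of the only secondary hydroxyl; the tertiary C4 hydroxyl is inert under these conditions.

Step 11
Reactants: 17 silyl enol ether/allylsilane
Product: 19 4β-hydroxy-8-oxo-14-nor-5α-dauc-9-en-6α-yl 3-methylbutanoate, via 9β-bromo-10α-silyl ketone 18 (not isolated)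
Conditions: N-bromosuccinimide, THF, −78 °C; then Bu4NF, AcOH, 0 °C
Reagents that add atoms: none
Why: Regiospecific bromination of the silyl enol ether at C9 (anti to the C10 silyl group), then fluoride-triggered anti-elimination of the vicinal bromide and silane gives the C9=C10 enone. The acetic acid buffer keeps the β-acyloxy ketone from eliminating.

Step 12
Reactants: 19 enone
Product: 20 4β,9α,10α-trihydroxy-8-oxo-14-nor-5α-daucan-6α-yl 3-methylbutanoate
Conditions: OsO4 (5 mol %), N-methylmorpholine N-oxide, citric acid, t-BuOH/H2O, rt
Reagents that add atoms: N-methylmorpholine N-oxide, C[N+]1([O-])CCOCC1; water, O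
Why: Osmium-catalysed syn-dihydroxylation of the cis-enone; the oxidant approaches anti to the angular C15 methyl on the adjacent C1, which sets 9α and 10α together. Citric acid keeps the medium weakly acidic and helps turnover with the electron-poor alkene.

Step 13
Reactants: 20 keto diol
Product: 21 4β-hydroxy-9α,10α-(isopropylidenedioxy)-8-oxo-14-nor-5α-daucan-6α-yl 3-methylbutanoate
Conditions: 2,2-dimethoxypropane, PPTS, CH2Cl2, rt
Reagents that add atoms: 2,2-dimethoxypropane, COC(C)(C)OC
Why: Acetonide formation on the cis-diol, so that the α-hydroxy ketone cannot chelate or rearrange during the Lewis-acidic olefination.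

Step 14
Reactants: 21 acetonide ketone
Product: 22 4β-hydroxy-9α,10α-(isopropylidenedioxy)-5α-dauc-8(14)-en-6α-yl 3-methylbutanoate
Conditions: Zn, CH2Br2, TiCl4, THF/CH2Cl2, 0 °C → rt
Reagents that add atoms: dibromomethane, BrCBr
Why: Takai–Lombardo methylenation is non-basic and selective for ketones over esters, so the β-acyloxy ketone is converted to the exocyclic alkene (C14) without elimination or epimerisation.

Step 15
Reactants: 22 acetonide alkene
Product: 23 4β,9α,10α-trihydroxy-5α-dauc-8(14)-en-6α-yl 3-methylbutanoate
Conditions: AcOH/H2O (4:1), 40 °C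
Reagents that add atoms: none
Why: Mild acid hydrolysis of the acetonide frees the allylic C9 hydroxyl that must direct the epoxidation; the ester and the exocyclic alkene tolerate aqueous acetic acid.

Step 16
Reactants: 23 allylic triol
Product: 24 (1S,4R,5S,6S,8S,9S,10S)-8,14-epoxy-4,9,10-trihydroxydaucan-6-yl 3-methylbutanoate (CNP0307265.1)
Conditions: VO(acac)2 (5 mol %), t-BuOOH, CH2Cl2, 0 °C
Reagents that add atoms: tert-butyl hydroperoxide, CC(C)(C)OO
Why: Vanadium-catalysed hydroxyl-directed epoxidation of the 1,1-disubstituted allylic alcohol: the peroxide bound to vanadium on the α-oriented C9 (and C10) oxygen is delivered to the α face of C8=C14, giving the epoxide oxygen α. The neutral conditions should be tolerated by the ester and the product epoxide.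

## Compound list

1 | (S)-terpinen-4-ol, (1S)-4-methyl-1-(propan-2-yl)cyclohex-3-en-1-ol | CC1=CC[C@](O)(C(C)C)CC1 | starting material
2 | triethyl{[(1S)-4-methyl-1-(propan-2-yl)cyclohex-3-en-1-yl]oxy}silane | CC1=CC[C@](O[Si](CC)(CC)CC)(C(C)C)CC1 | intermediate
3 | (3S)-6-oxo-3-(propan-2-yl)-3-[(triethylsilyl)oxy]heptanal | O=CC[C@](O[Si](CC)(CC)CC)(C(C)C)CCC(C)=O | intermediate
4 | (5R)-2-methyl-5-(propan-2-yl)-5-[(triethylsilyl)oxy]cyclopent-1-ene-1-carbaldehyde | O=CC1=C(C)CC[C@@]1(O[Si](CC)(CC)CC)C(C)C | intermediate
5 | 1-{(5R)-2-methyl-5-(propan-2-yl)-5-[(triethylsilyl)oxy]cyclopent-1-en-1-yl}ethan-1-ol (carbinol epimers; bromomagnesium alkoxide in the flask) | CC(O)C1=C(C)CC[C@@]1(O[Si](CC)(CC)CC)C(C)C | intermediate (not isolated)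
6 | (1R)-2-(1-hydroxyethyl)-3-methyl-1-(propan-2-yl)cyclopent-2-en-1-ol (carbinol epimers) | CC(O)C1=C(C)CC[C@@]1(O)C(C)C | intermediate
7 | 1-[(5R)-5-hydroxy-2-methyl-5-(propan-2-yl)cyclopent-1-en-1-yl]ethan-1-one | CC(=O)C1=C(C)CC[C@@]1(O)C(C)C | intermediate
8 | methoxyallene (1-methoxypropa-1,2-diene) | COC=C=C | starting material
9 | tert-butyl(1-methoxypropa-1,2-dien-1-yl)dimethylsilane | COC(=C=C)[Si](C)(C)C(C)(C)C | intermediate (not isolated)
10 | tert-butyl[1-methoxy-3-(trimethylsilyl)propa-1,2-dien-1-yl]dimethylsilane | COC(=C=C[Si](C)(C)C)[Si](C)(C)C(C)(C)C | intermediate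
11 | (2E)-1-[tert-butyl(dimethyl)silyl]-3-(trimethylsilyl)prop-2-en-1-one | C[Si](C)(C)/C=C/C(=O)[Si](C)(C)C(C)(C)C | intermediate
12 | dilithium salt of (4E)-3-[tert-butyl(dimethyl)silyl]-3-hydroxy-1-[(5R)-5-hydroxy-2-methyl-5-(propan-2-yl)cyclopent-1-en-1-yl]-5-(trimethylsilyl)pent-4-en-1-one (C8 epimers) | [Li+].[Li+].C[Si](C)(C)/C=C/C([O-])([Si](C)(C)C(C)(C)C)CC(=O)C1=C(C)CC[C@@]1([O-])C(C)C | intermediate (not isolated)
13 | dilithium cis-dialkenylcyclopropanolate: 2-[(tert-butyldimethylsilyl)oxy]-1-[(5R)-2-methyl-5-oxido-5-(propan-2-yl)cyclopent-1-en-1-yl]-2-[(E)-2-(trimethylsilyl)ethenyl]cyclopropan-1-olate, the two alkenyl groups cis | [Li+].[Li+].[O-][C@@]1(C2=C(C)CC[C@@]2([O-])C(C)C)C[C@]1(O[Si](C)(C)C(C)(C)C)/C=C/[Si](C)(C)C | intermediate (not isolated)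
14 | dilithium 8-[(tert-butyldimethylsilyl)oxy]-10α-(trimethylsilyl)-14-nordauca-5,8-diene-4β,6-diolate | [Li+].[Li+].[O-]C1=C2[C@]([O-])(C(C)C)CC[C@]2(C)[C@H]([Si](C)(C)C)C=C(O[Si](C)(C)C(C)(C)C)C1 | intermediate (not isolated)
15 | 8-[(tert-butyldimethylsilyl)oxy]-4β-hydroxy-10α-(trimethylsilyl)-14-nor-5α-dauc-8-en-6-one | O=C1CC(O[Si](C)(C)C(C)(C)C)=C[C@@H]([Si](C)(C)C)[C@@]2(C)CC[C@@](O)(C(C)C)[C@H]12 | intermediate
16 | 8-[(tert-butyldimethylsilyl)oxy]-10α-(trimethylsilyl)-14-nor-5α-dauc-8-ene-4β,6α-diol | O[C@H]1CC(O[Si](C)(C)C(C)(C)C)=C[C@@H]([Si](C)(C)C)[C@@]2(C)CC[C@@](O)(C(C)C)[C@H]12 | intermediate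
17 | 8-[(tert-butyldimethylsilyl)oxy]-4β-hydroxy-10α-(trimethylsilyl)-14-nor-5α-dauc-8-en-6α-yl 3-methylbutanoate | CC(C)CC(=O)O[C@H]1CC(O[Si](C)(C)C(C)(C)C)=C[C@@H]([Si](C)(C)C)[C@@]2(C)CC[C@@](O)(C(C)C)[C@H]12 | intermediate
18 | 9β-bromo-4β-hydroxy-8-oxo-10α-(trimethylsilyl)-14-nor-5α-daucan-6α-yl 3-methylbutanoate | CC(C)CC(=O)O[C@H]1CC(=O)[C@H](Br)[C@@H]([Si](C)(C)C)[C@@]2(C)CC[C@@](O)(C(C)C)[C@H]12 | intermediate (not isolated)
19 | 4β-hydroxy-8-oxo-14-nor-5α-dauc-9-en-6α-yl 3-methylbutanoate | CC(C)CC(=O)O[C@H]1CC(=O)C=C[C@@]2(C)CC[C@@](O)(C(C)C)[C@H]12 | intermediate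
20 | 4β,9α,10α-trihydroxy-8-oxo-14-nor-5α-daucan-6α-yl 3-methylbutanoate | CC(C)CC(=O)O[C@H]1CC(=O)[C@@H](O)[C@@H](O)[C@@]2(C)CC[C@@](O)(C(C)C)[C@H]12 | intermediate
21 | 4β-hydroxy-9α,10α-(isopropylidenedioxy)-8-oxo-14-nor-5α-daucan-6α-yl 3-methylbutanoate | CC(C)CC(=O)O[C@H]1CC(=O)[C@H]3OC(C)(C)O[C@H]3[C@@]2(C)CC[C@@](O)(C(C)C)[C@H]12 | intermediate
22 | 4β-hydroxy-9α,10α-(isopropylidenedioxy)-5α-dauc-8(14)-en-6α-yl 3-methylbutanoate | CC(C)CC(=O)O[C@H]1CC(=C)[C@H]3OC(C)(C)O[C@H]3[C@@]2(C)CC[C@@](O)(C(C)C)[C@H]12 | intermediate
23 | 4β,9α,10α-trihydroxy-5α-dauc-8(14)-en-6α-yl 3-methylbutanoate | CC(C)CC(=O)O[C@H]1CC(=C)[C@@H](O)[C@@H](O)[C@@]2(C)CC[C@@](O)(C(C)C)[C@H]12 | intermediate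
24 | (1S,4R,5S,6S,8S,9S,10S)-8,14-epoxy-4,9,10-trihydroxydaucan-6-yl 3-methylbutanoate (4β,9α,10α-triol, 6α-ester, epoxide oxygen α) | CC(C)CC(=O)O[C@H]1C[C@]2(CO2)[C@@H](O)[C@@H](O)[C@@]2(C)CC[C@@](O)(C(C)C)[C@H]12 | target

## Step count and risks

Total step count: 16 (14 in the main line, 2 for acylsilane 11). Longest linear sequence: 14 steps (steps 1–5 and 8–16).

Least certain steps:

**Step 8 (key step).** Three things may go wrong:
- Ring closure of the siloxyallyl lithium onto the C6 carbonyl may be slow, because that carbonyl is flanked by the C1 methyl and the quaternary C4. The anion could then be protonated or close through C10 to a five-membered carbinol.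
- Facial selectivity at C1 may be poor if the lithium bridge between the C4 and C6 oxygens does not dominate the boat transition state.
- Some γ-deprotonation of 7 may compete.

Fallback (reversed polarity: the ring-side carbon becomes the carbanion and attacks an unhindered side-chain ketone). It sets out from 4 and comes back at 15. Bu4NF frees the tertiary alcohol to give (5R)-5-hydroxy-2-methyl-5-(propan-2-yl)cyclopent-1-ene-1-carbaldehyde F1. PhMe2SiLi (2 equiv, THF, −78 °C) adds to the aldehyde to give the α-silyl carbinol F2, and Swern oxidation gives the acylsilane F3. F3 is deprotonated at the hydroxyl with LiN(SiMe3)2 and treated with commercial (E)-4-(trimethylsilyl)but-3-en-2-one that has been deprotonated at its methyl group with LiN(iPr)2 (−78 → −20 °C). The same addition, Brook rearrangement, cyclopropanolate and oxy-Cope sequence follows, and the resulting C8 enolate is trapped with t-BuMe2SiCl/HMPA to give the bis(silyl enol ether) F4. Citric acid in MeOH at 0 °C cleaves only the labile dimethylphenylsilyl enol ether at C6, and protonation at C5 as in step 8 gives 15.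

**Step 3.** β-Elimination of the silanolate from the open-chain aldehyde may occur before cyclisation, or the cyclised aldol may dehydrate towards C4 instead of C1, which would destroy the stereocentre.

Fallback (separate addition and leaving-group-controlled dehydration). It sets out from 3 and comes back at 4. L-Proline (DMSO, rt) effects the intramolecular aldol addition only, giving the β-hydroxy aldehyde F5. Methanesulfonyl chloride/Et3N then converts its single free hydroxyl into the mesylate F6, which loses methanesulfonate by E1cB elimination to give 4.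

**Step 9.** Ligand exchange at the hindered tertiary hydroxyl may be too slow (no reduction, or loss of facial control), and the silyl enol ether may be protonated by the acetic acid medium.

Fallback (stereo-inversion instead of directed delivery). It sets out from 15 and comes back at 17. NaBH4/CeCl3·7H2O (MeOH, −78 °C) under steric control, with hydride entering from the α face away from C15 and the C4 hydroxyl, should give the 6β-alcohol F7. Mitsunobu esterification of F7 with 3-methylbutanoic acid (PPh3, diisopropyl azodicarboxylate) inverts C6 and gives 17 directly.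

**Step 16.** Facial selectivity may be poor if the C9 hydroxyl lies near the plane of the exocyclic alkene in the flexible seven-membered ring, and some oxidation of the allylic alcohol may occur.

Fallback (epoxide by ring closure of a diol). It sets out from 23 and comes back at 24. OsO4·TMEDA (CH2Cl2, −78 °C), a hydrogen-bond-directed dihydroxylation syn to the C9 hydroxyl, gives the 8α,14-diol, that is the pentaol F8. Selective sulfonylation of the primary C14 hydroxyl (TsCl, Et3N, cat. Bu2SnO) gives the tosylate F9. DBU then closes the epoxide by attack of the C8 oxygen on C14 with retention at C8, giving 24.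

## Further compounds

F1 | step 8 | (5R)-5-hydroxy-2-methyl-5-(propan-2-yl)cyclopent-1-ene-1-carbaldehyde | O=CC1=C(C)CC[C@@]1(O)C(C)C
F2 | step 8 | (1R)-2-{[dimethyl(phenyl)silyl](hydroxy)methyl}-3-methyl-1-(propan-2-yl)cyclopent-2-en-1-ol (carbinol epimers) | C[Si](C)(c1ccccc1)C(O)C1=C(C)CC[C@@]1(O)C(C)C
F3 | step 8 | [dimethyl(phenyl)silyl][(5R)-5-hydroxy-2-methyl-5-(propan-2-yl)cyclopent-1-en-1-yl]methanone | C[Si](C)(c1ccccc1)C(=O)C1=C(C)CC[C@@]1(O)C(C)C
F4 | step 8 | 8-[(tert-butyldimethylsilyl)oxy]-6-{[dimethyl(phenyl)silyl]oxy}-10α-(trimethylsilyl)-14-nordauca-5,8-dien-4β-ol | C[Si](C)(c1ccccc1)OC1=C2[C@](O)(C(C)C)CC[C@]2(C)[C@H]([Si](C)(C)C)C=C(O[Si](C)(C)C(C)(C)C)C1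
F5 | step 3 | (5R)-2-hydroxy-2-methyl-5-(propan-2-yl)-5-[(triethylsilyl)oxy]cyclopentane-1-carbaldehyde (new centres as formed) | O=CC1C(C)(O)CC[C@@]1(O[Si](CC)(CC)CC)C(C)C
F6 | step 3 | (3R)-2-formyl-1-methyl-3-(propan-2-yl)-3-[(triethylsilyl)oxy]cyclopentyl methanesulfonate | O=CC1C(C)(OS(C)(=O)=O)CC[C@@]1(O[Si](CC)(CC)CC)C(C)C
F7 | step 9 | 8-[(tert-butyldimethylsilyl)oxy]-10α-(trimethylsilyl)-14-nor-5α-dauc-8-ene-4β,6β-diol | O[C@@H]1CC(O[Si](C)(C)C(C)(C)C)=C[C@@H]([Si](C)(C)C)[C@@]2(C)CC[C@@](O)(C(C)C)[C@H]12
F8 | step 16 | 4β,8α,9α,10α,14-pentahydroxy-5α-daucan-6α-yl 3-methylbutanoate | CC(C)CC(=O)O[C@H]1C[C@](O)(CO)[C@@H](O)[C@@H](O)[C@@]2(C)CC[C@@](O)(C(C)C)[C@H]12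
F9 | step 16 | 4β,8α,9α,10α-tetrahydroxy-14-[(4-methylbenzenesulfonyl)oxy]-5α-daucan-6α-yl 3-methylbutanoate | CC(C)CC(=O)O[C@H]1C[C@](O)(COS(=O)(=O)c3ccc(C)cc3)[C@@H](O)[C@@H](O)[C@@]2(C)CC[C@@](O)(C(C)C)[C@H]12
A1 | alternative 1 | 3-methylcyclopent-2-en-1-one | CC1=CC(=O)CC1
A2 | alternative 1 | metathesis precursor: ring A with a C1 vinyl group and the C5 side chain CH(OSiMe2t-Bu)CH2C(=O)CH=CH2 (6α-silyloxy, 4β-hydroxy) | CC(C)(C)[Si](C)(C)O[C@@H](CC(=O)C=C)[C@H]1[C@](O)(C(C)C)CC[C@]1(C)C=C
A3 | alternative 1 | 6α-[(tert-butyldimethylsilyl)oxy]-4β-hydroxy-14-nor-5α-dauc-9-en-8-one | CC(C)(C)[Si](C)(C)O[C@H]1CC(=O)C=C[C@@]2(C)CC[C@@](O)(C(C)C)[C@H]12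
A4 | alternative 2 | trans-hydrindanone lacking C9: (ring B as cyclohexanone) 6α-[(tert-butyldimethylsilyl)oxy]-4β-hydroxy ketone with C8 carbonyl bonded to C10 | O=C1C[C@H](O[Si](C)(C)C(C)(C)C)[C@H]2[C@](O)(C(C)C)CC[C@]2(C)C1
A5 | alternative 3 | ene precursor: ring-A C5 carbaldehyde with the C1 side chain as 9,10-acetonide bearing an isopropenyl group | O=C[C@H]1[C@](O)(C(C)C)CC[C@]1(C)[C@@H]2OC(C)(C)O[C@@H]2C(C)=C
A6 | alternative 3 | 9α,10α-(isopropylidenedioxy)-5α-dauc-8(14)-ene-4β,6α-diol | O[C@H]1CC(=C)[C@H]3OC(C)(C)O[C@H]3[C@@]2(C)CC[C@@](O)(C(C)C)[C@H]12
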